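**Plan**
Retrosynthetic cuts: the C15–O palmitate; C8=C17 (from an 8-ketone); then, after adding a C1=C2 double bond, C3–C4 and C5–C10 together (retro-[4+2]), which opens rings A and B to one acyclic trienoic acid.
Enabling feature: ring A is a cyclohexane whose C4 bears CO2H (so C4=C5 is an α-methyl enoic acid dienophile) and whose C10 bears the angular methyl (so C10=C1–C2=C3 is a diene with that methyl on its terminus); C6–C9 of ring B are the tether, and C8, the later C=CH2 carbon, can carry a temporary oxygen.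
Forward order: geraniol supplies C9 and C11–C16; C8/C7 come by olefination, C10/C1 by alkynylalane opening of an epoxide, C2/C3 by carboalumination–vinylation, C6/C5 by a cyanomethyl anion, C4/C18/C19 by Z-selective olefination.
Rings A and B then close in one intramolecular Diels–Alder step; hydrogenation of C1=C2, C8 oxidation and methylenation, PMB removal and palmitoylation finish the route.
Stereochemistry: one catalytic asymmetric epoxidation sets C8 and, after SN2 inversion, C9; C5, C10 and C4 are relayed in the cycloaddition by the chair tether, the E-diene (trans fusion) and the Z-enoic acid (axial CO2H).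

Key step: step 13

Remark: labdane numbering (C1–C20) is used to locate atoms in all intermediates; PMB = 4-methoxybenzyl, TBS = tert-butyldimethylsilyl; geraniol is the only carbon starting material and all reagents named are catalogue chemicals.

Step 1
Reactants: 1 geraniol
Product: 2 geranyl PMB ether
Conditions: NaH, PMBCl, Bu4NI (cat.), THF/DMF, 0 °C → rt
Reagents that add atoms: 4-methoxybenzyl chloride COc1ccc(CCl)cc1
Why: Williamson etherification of the primary allylic alkoxide installs a protecting group that is orthogonal to the later silyl ether and should survive the basic, hydridic and thermal steps.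

Step 2
Reactants: 2 geranyl PMB ether
Product: 4 (4E)-4-methyl-6-(PMB-oxy)hex-4-enal, via 6,7-epoxide 3 (not isolated)
Conditions: mCPBA (1.0 equiv), CH2Cl2, −20 °C; then H5IO6, THF/H2O, 0 °C
Reagents that add atoms: 3-chloroperbenzoic acid OOC(=O)c1cccc(Cl)c1
Why: Prilezhaev epoxidation should occur at the more electron-rich distal alkene (the 2,3-alkene is deactivated by the allylic ether) and periodic acid cleavage of the epoxide through its diol releases the aldehyde and acetone.

Step 3
Reactants: 4 aldehyde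
Product: 5 ethyl (2E,6E)-6-methyl-8-(PMB-oxy)octa-2,6-dienoate
Conditions: (EtO)2P(O)CH2CO2Et, NaH, THF, 0 °C
Reagents that add atoms: triethyl phosphonoacetate CCOC(=O)CP(=O)(OCC)OCC
Why: Horner–Wadsworth–Emmons olefination with a stabilised phosphonate is reliably E-selective with unbranched aldehydes and adds C8 and C7.

Step 4
Reactants: 5 dienoate
Product: 6 (2E,6E)-6-methyl-8-(PMB-oxy)octa-2,6-dien-1-ol
Conditions: DIBAL-H (2.2 equiv), CH2Cl2, −78 °C
Reagents that add atoms: none
Why: 1,2-Reduction of the enoate by DIBAL-H gives the allylic alcohol that directs the next epoxidation.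

Step 5
Reactants: 6 dienol
Product: 7 (2R,3R)-epoxy alcohol
Conditions: Ti(OiPr)4 (10 mol%), D-(−)-diisopropyl tartrate (12 mol%), t-BuOOH, 4 Å MS, CH2Cl2, −20 °C
Reagents that add atoms: tert-butyl hydroperoxide CC(C)(C)OO
Why: Sharpless asymmetric epoxidation is directed by the allylic hydroxyl, so the remote trisubstituted alkene is untouched, and the D-tartrate ligand should deliver oxygen to the face that gives the (2R,3R)-epoxide, which fixes C8 and, after inversion, C9.

Step 6
Reactants: 7 epoxy alcohol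
Product: 9 (2S,3R,6E)-3-ethynyl-6-methyl-8-(PMB-oxy)oct-6-ene-1,2-diol, via C-silyl alkynyl diol 8 (not isolated)
Conditions: TMSC≡CH, n-BuLi, Et2AlCl (4 equiv each), toluene, −78 → 0 °C, then 7, 0 °C → rt; aq. Rochelle salt; then K2CO3, MeOH, rt
Reagents that add atoms: (trimethylsilyl)acetylene C#C[Si](C)(C)C
Why: Alkynylalane opening of a 2,3-epoxy alcohol takes place at C3 by SN2 inversion, which puts the ethynyl group on C9 with the C8 hydroxyl and the C9 side chain in the syn relationship the key step needs, and methanolysis removes the C-silyl group.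

Step 7
Reactants: 9 alkynyl diol
Product: 11 (2S,3R,6E)-6-methyl-8-(PMB-oxy)-3-[(2E)-penta-2,4-dien-2-yl]oct-6-ene-1,2-diol, via alkenyldimethylalane 10 (not isolated)
Conditions: Me3Al (5 equiv), Cp2ZrCl2 (0.5 equiv), (CH2Cl)2, rt; then ZnCl2, vinyl bromide, Pd(PPh3)4 (5 mol%), THF, rt
Reagents that add atoms: trimethylaluminium C[Al](C)C; vinyl bromide C=CBr
Why: Zirconium-catalysed syn-carboalumination puts methyl on C10 and aluminium on C1 (cis to each other), and Negishi cross-coupling with vinyl bromide proceeds with retention, so the diene should have C9 trans to C2 and the methyl group inside.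

Step 8
Reactants: 11 dienyl diol
Product: 13 (2S)-2-[(3E,5R,8E)-4,8-dimethyl-10-(PMB-oxy)deca-1,3,8-trien-5-yl]oxirane, via primary tosylate 12 (not isolated)
Conditions: TsCl, Et3N, Bu2SnO (2 mol%), CH2Cl2, 0 °C; then K2CO3, MeOH, rt
Reagents that add atoms: none
Why: Tin-catalysed sulfonylation is selective for the primary hydroxyl of a 1,2-diol and the intramolecular Williamson closure leaves the C8–O bond intact, so C8 keeps its configuration.

Step 9
Reactants: 13 terminal epoxide
Product: 15 (4R,5R,6E)-silyloxy dienenitrile, via lithium alkoxide 14 (not isolated)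
Conditions: MeCN, n-BuLi (1.2 equiv), THF, −78 °C, then 13, −78 → −20 °C; then TBSOTf, −78 → 0 °C
Reagents that add atoms: acetonitrile CC#N; tert-butyldimethylsilyl trifluoromethanesulfonate CC(C)(C)[Si](C)(C)OS(=O)(=O)C(F)(F)F
Why: SN2 opening of the terminal epoxide at its CH2 carbon by the cyanomethyl anion adds C6 and C5 at low temperature, and the resulting alkoxide is O-silylated in the same flask.

Step 10
Reactants: 15 nitrile
Product: 17 (4R,5R,6E)-silyloxy dienal, via N-aluminoimine 16 (not isolated)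
Conditions: DIBAL-H (1.2 equiv), toluene, −78 °C; aq. Rochelle salt, rt
Reagents that add atoms: water O
Why: Partial nitrile reduction stops at the N-aluminoimine after one hydride transfer, and hydrolysis on work-up gives the C5 aldehyde.

Step 11
Reactants: 17 aldehyde
Product: 18 ethyl (2Z,6R,7R,8E)-trienoate
Conditions: (CF3CH2O)2P(O)CH(CH3)CO2Et, KHMDS, 18-crown-6, THF, −78 °C
Reagents that add atoms: ethyl 2-[bis(2,2,2-trifluoroethoxy)phosphoryl]propanoate CCOC(=O)C(C)P(=O)(OCC(F)(F)F)OCC(F)(F)F
Why: Still–Gennari olefination (electron-poor phosphonate, dissociated potassium counter-ion, fast elimination from the kinetic adduct) should give the (Z)-2-methyl enoate whose geometry later defines C4.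

Step 12
Reactants: 18 ethyl trienoate
Product: 19 (2Z,6R,7R,8E)-trienoic acid
Conditions: LiOH, THF/MeOH/H2O, 40 °C; then 1 M HCl to pH 4
Reagents that add atoms: lithium hydroxide [Li+].[OH-]
Why: Saponification by acyl–oxygen cleavage is done while the ester is still unhindered, because the axial neopentyl C19 ester of the cycloadduct would resist hydrolysis.

Step 13
Reactants: 19 trienoic acid
Product: 20 8α-(TBS-oxy)-15-(PMB-oxy)-17-norlabda-1,13E-dien-19-oic acid
Conditions: toluene (0.01 M), BHT (cat.), silanised sealed tube, 180 °C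
Reagents that add atoms: none
Why: Heating should trigger a concerted suprafacial [4+2] cycloaddition between the C10=C1–C2=C3 diene and the C4=C5 (Z)-2-methyl enoic acid, forming C3–C4 and C5–C10 together; the closest known reaction type is the type-1 intramolecular Diels–Alder reaction of 2,8,10-undecatrienoates (1,7,9-decatrienes) to trans-octalins, including cases with a methyl-bearing diene terminus. Ring A is closed by the cycloaddition itself through both new σ-bonds, and ring B by the C5–C10 bond across the four-carbon C6–C9 tether held in a chair-like anti arrangement. C4 follows from the Z-dienophile geometry (CO2H cis to C6, hence syn to the angular methyl, the axial C19 position), the trans C5/C10 fusion from the E-diene (tether outside, methyl inside) reacting with CO2H exo and the α-methyl endo, and the absolute sense from C9. The step needs anti (trans-fused) over syn (cis-fused) selectivity and π-facial selectivity. The former should be secured by the α-methyl group of the dienophile, since α-substituted dienophiles prefer the carbonyl-exo mode and the syn mode would press C18 against the inside C20 methyl. The latter should be secured by the trans-diequatorial C8-OTBS and C9 side chain, which fit the chair tether on only one diene face, the one that places H9 anti to the new angular methyl.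

Step 14
Reactants: 20 cycloadduct
Product: 21 8α-(TBS-oxy)-15-(PMB-oxy)-17-norlabd-13E-en-19-oic acid
Conditions: H2 (3 atm), RhCl(PPh3)3 (10 mol%), benzene/EtOH, rt
Reagents that add atoms: none
Why: Homogeneous rhodium-catalysed hydrogenation reduces the cis-disubstituted ring alkene and should leave the trisubstituted side-chain alkene, the PMB ether and the acid untouched.

Step 15
Reactants: 21 silyl ether
Product: 22 8α-hydroxy-15-(PMB-oxy)-17-norlabd-13E-en-19-oic acid
Conditions: TBAF (5 equiv), THF, 50 °C; aq. NH4Cl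
Reagents that add atoms: none
Why: Fluoride-induced desilylation frees the equatorial C8 hydroxyl, whose role as a control element is over, while the PMB ether is inert to fluoride.

Step 16
Reactants: 22 hydroxy acid
Product: 23 15-(PMB-oxy)-8-oxo-17-norlabd-13E-en-19-oic acid
Conditions: DMP (1.5 equiv), CH2Cl2, rt
Reagents that add atoms: none
Why: Dess–Martin oxidation converts the secondary alcohol into the C8 ketone under near-neutral conditions that tolerate the free acid, the alkene and the PMB ether.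

Step 17
Reactants: 23 keto acid
Product: 24 15-(PMB-oxy)labda-8(17),13E-dien-19-oic acid
Conditions: Ph3PCH3Br (5 equiv), KOtBu (4.5 equiv), THF, 0 → 50 °C; aq. citric acid
Reagents that add atoms: methyltriphenylphosphonium bromide C[P+](c1ccccc1)(c1ccccc1)c1ccccc1.[Br-]
Why: Wittig methylenation with the non-stabilised ylide (one equivalent is consumed by the acid) installs C17, and any base-induced epimerisation at C9 is harmless because the equatorial 9β side chain is the thermodynamic isomer.

Step 18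
Reactants: 24 PMB ether
Product: 25 isocupressic acid
Conditions: DDQ (1.3 equiv), CH2Cl2/pH 7 buffer, 0 °C
Reagents that add atoms: none
Why: Oxidative PMB cleavage by DDQ (hydride abstraction at the electron-rich benzylic carbon, then hydrolysis of the oxocarbenium ion) frees the allylic alcohol without touching the two alkenes or the acid.

Step 19
Reactants: 25 isocupressic acid
Product: 26 target CNP0323052.1
Conditions: palmitoyl chloride (1.1 equiv), pyridine, CH2Cl2, 0 °C; then H2O/pyridine, rt
Reagents that add atoms: palmitoyl chloride CCCCCCCCCCCCCCCC(=O)Cl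
Why: O-Acylation (nucleophilic acyl substitution) of the unhindered primary allylic alcohol is much faster than reaction at the hindered tertiary carboxyl group, and any mixed anhydride formed there should be hydrolysed at its palmitoyl carbonyl in the aqueous pyridine work-up.

**Compound list**
1 | geraniol, (2E)-3,7-dimethylocta-2,6-dien-1-ol | CC(C)=CCC/C(C)=C/CO | starting material
2 | geranyl PMB ether, 1-({[(2E)-3,7-dimethylocta-2,6-dien-1-yl]oxy}methyl)-4-methoxybenzene | CC(C)=CCC/C(C)=C/COCc1ccc(OC)cc1 | intermediate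
3 | 2,2-dimethyl-3-{(3E)-3-methyl-5-[(4-methoxybenzyl)oxy]pent-3-en-1-yl}oxirane, racemic at the ring CH, not isolated | CC1(C)OC1CC/C(C)=C/COCc2ccc(OC)cc2 | intermediate
4 | (4E)-4-methyl-6-[(4-methoxybenzyl)oxy]hex-4-enal | O=CCC/C(C)=C/COCc1ccc(OC)cc1 | intermediate
5 | ethyl (2E,6E)-6-methyl-8-[(4-methoxybenzyl)oxy]octa-2,6-dienoate | CCOC(=O)/C=C/CC/C(C)=C/COCc1ccc(OC)cc1 | intermediate
6 | (2E,6E)-6-methyl-8-[(4-methoxybenzyl)oxy]octa-2,6-dien-1-ol | OC/C=C/CC/C(C)=C/COCc1ccc(OC)cc1 | intermediate
7 | [(2R,3R)-3-{(3E)-3-methyl-5-[(4-methoxybenzyl)oxy]pent-3-en-1-yl}oxiran-2-yl]methanol | OC[C@H]1O[C@@H]1CC/C(C)=C/COCc2ccc(OC)cc2 | intermediate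
8 | (2S,3R,6E)-6-methyl-8-[(4-methoxybenzyl)oxy]-3-[(trimethylsilyl)ethynyl]oct-6-ene-1,2-diol, not isolated | C[Si](C)(C)C#C[C@@H](CC/C(C)=C/COCc1ccc(OC)cc1)[C@H](O)CO | intermediate
9 | (2S,3R,6E)-3-ethynyl-6-methyl-8-[(4-methoxybenzyl)oxy]oct-6-ene-1,2-diol | C#C[C@@H](CC/C(C)=C/COCc1ccc(OC)cc1)[C@H](O)CO | intermediate
10 | (E)-alkenyldimethylalane from 9 (Al on C1 trans to C9, both hydroxyls as dimethylaluminium alkoxides), not isolated | C[Al](C)/C=C(\C)[C@@H](CC/C(C)=C/COCc1ccc(OC)cc1)[C@H](O[Al](C)C)CO[Al](C)C | intermediate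
11 | (2S,3R,6E)-6-methyl-8-[(4-methoxybenzyl)oxy]-3-[(2E)-penta-2,4-dien-2-yl]oct-6-ene-1,2-diol | C=C/C=C(\C)[C@@H](CC/C(C)=C/COCc1ccc(OC)cc1)[C@H](O)CO | intermediate
12 | 1-O-(4-methylbenzenesulfonate) of 11, not isolated | C=C/C=C(\C)[C@@H](CC/C(C)=C/COCc1ccc(OC)cc1)[C@H](O)COS(=O)(=O)c2ccc(C)cc2 | intermediate
13 | (2S)-2-{(3E,5R,8E)-4,8-dimethyl-10-[(4-methoxybenzyl)oxy]deca-1,3,8-trien-5-yl}oxirane | C=C/C=C(\C)[C@@H](CC/C(C)=C/COCc1ccc(OC)cc1)[C@H]2CO2 | intermediate
14 | lithium alkoxide of (4R,5R,6E)-4-hydroxy-6-methyl-5-{(3E)-3-methyl-5-[(4-methoxybenzyl)oxy]pent-3-en-1-yl}nona-6,8-dienenitrile, not isolated | C=C/C=C(\C)[C@@H](CC/C(C)=C/COCc1ccc(OC)cc1)[C@H]([O-])CCC#N.[Li+] | intermediate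
15 | (4R,5R,6E)-4-[(tert-butyldimethylsilyl)oxy]-6-methyl-5-{(3E)-3-methyl-5-[(4-methoxybenzyl)oxy]pent-3-en-1-yl}nona-6,8-dienenitrile | C=C/C=C(\C)[C@@H](CC/C(C)=C/COCc1ccc(OC)cc1)[C@H](O[Si](C)(C)C(C)(C)C)CCC#N | intermediate
16 | N-(diisobutylalumino)imine of aldehyde 17, not isolated | C=C/C=C(\C)[C@@H](CC/C(C)=C/COCc1ccc(OC)cc1)[C@H](O[Si](C)(C)C(C)(C)C)CCC=N[Al](CC(C)C)CC(C)C | intermediate
17 | (4R,5R,6E)-4-[(tert-butyldimethylsilyl)oxy]-6-methyl-5-{(3E)-3-methyl-5-[(4-methoxybenzyl)oxy]pent-3-en-1-yl}nona-6,8-dienal | C=C/C=C(\C)[C@@H](CC/C(C)=C/COCc1ccc(OC)cc1)[C@H](O[Si](C)(C)C(C)(C)C)CCC=O | intermediate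
18 | ethyl (2Z,6R,7R,8E)-6-[(tert-butyldimethylsilyl)oxy]-2,8-dimethyl-7-{(3E)-3-methyl-5-[(4-methoxybenzyl)oxy]pent-3-en-1-yl}undeca-2,8,10-trienoate | C=C/C=C(\C)[C@@H](CC/C(C)=C/COCc1ccc(OC)cc1)[C@H](O[Si](C)(C)C(C)(C)C)CC/C=C(/C)C(=O)OCC | intermediate
19 | (2Z,6R,7R,8E)-6-[(tert-butyldimethylsilyl)oxy]-2,8-dimethyl-7-{(3E)-3-methyl-5-[(4-methoxybenzyl)oxy]pent-3-en-1-yl}undeca-2,8,10-trienoic acid | C=C/C=C(\C)[C@@H](CC/C(C)=C/COCc1ccc(OC)cc1)[C@H](O[Si](C)(C)C(C)(C)C)CC/C=C(/C)C(=O)O | intermediate
20 | 8α-[(tert-butyldimethylsilyl)oxy]-15-[(4-methoxybenzyl)oxy]-17-norlabda-1,13E-dien-19-oic acid (5α-H, 9α-H, 10β-CH3, axial 4β-CO2H) | CC(C)(C)[Si](C)(C)O[C@@H]1CC[C@@H]2[C@](C)(C=CC[C@]2(C)C(=O)O)[C@H]1CC/C(C)=C/COCc3ccc(OC)cc3 | intermediate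
21 | 8α-[(tert-butyldimethylsilyl)oxy]-15-[(4-methoxybenzyl)oxy]-17-norlabd-13E-en-19-oic acid | CC(C)(C)[Si](C)(C)O[C@@H]1CC[C@@H]2[C@](C)(CCC[C@]2(C)C(=O)O)[C@H]1CC/C(C)=C/COCc3ccc(OC)cc3 | intermediate
22 | 8α-hydroxy-15-[(4-methoxybenzyl)oxy]-17-norlabd-13E-en-19-oic acid | O[C@@H]1CC[C@@H]2[C@](C)(CCC[C@]2(C)C(=O)O)[C@H]1CC/C(C)=C/COCc3ccc(OC)cc3 | intermediate
23 | 15-[(4-methoxybenzyl)oxy]-8-oxo-17-norlabd-13E-en-19-oic acid | O=C1CC[C@@H]2[C@](C)(CCC[C@]2(C)C(=O)O)[C@H]1CC/C(C)=C/COCc3ccc(OC)cc3 | intermediate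
24 | 15-[(4-methoxybenzyl)oxy]labda-8(17),13E-dien-19-oic acid | C=C1CC[C@@H]2[C@](C)(CCC[C@]2(C)C(=O)O)[C@H]1CC/C(C)=C/COCc3ccc(OC)cc3 | intermediate
25 | isocupressic acid, (1S,4aR,5S,8aR)-5-[(3E)-5-hydroxy-3-methylpent-3-en-1-yl]-1,4a-dimethyl-6-methylidenedecahydronaphthalene-1-carboxylic acid | C=C1CC[C@@H]2[C@](C)(CCC[C@]2(C)C(=O)O)[C@H]1CC/C(C)=C/CO | intermediate
26 | CNP0323052.1, 15-(hexadecanoyloxy)labda-8(17),13E-dien-19-oic acid | C=C1CC[C@@H]2[C@](C)(CCC[C@]2(C)C(=O)O)[C@H]1CC/C(C)=C/COC(=O)CCCCCCCCCCCCCCC | target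

**Step count and risks**
Total: 19 steps. Longest linear sequence: 19 steps (geraniol to 26; the route is fully linear).

Steps most likely to fail:

1. Step 13. The hindered diene (methyl inside) needs a high temperature, at which anti/syn (trans/cis fusion) and facial selectivity may erode, and a [1,5]-hydrogen shift from the inside methyl may consume the diene. The fallback moves the cycloaddition to a Lewis-acid-promoted reaction of the enal at low temperature. It sets out from 18: DIBAL-H (CH2Cl2, −78 °C) gives the (2Z)-trienol F1, and MnO2 (CH2Cl2, rt) gives the (2Z)-2-methyl trienal F2. Me2AlCl (CH2Cl2, −78 → −20 °C) should then promote the intramolecular Diels–Alder reaction in the carbonyl-exo mode typical of α-substituted enals, which is the trans-fused mode here, to give the C19 aldehyde F3. Pinnick oxidation (NaClO2, NaH2PO4, 2-methyl-2-butene, t-BuOH/H2O) returns to the route at 20.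

2. Step 7. Carbometalation of the branched alkyne may be slow or misdirected by the aluminium alkoxides of the free diol, and the alkenylalane may be protonated before it couples. The fallback isolates a stable alkenyl halide. It sets out from 9: 2,2-dimethoxypropane with PPTS gives the acetonide F4, and Me3Al/Cp2ZrCl2 then I2 gives the (E)-iodoalkene F5. Stille coupling with tributyl(vinyl)stannane (Pd(PPh3)4, CuI, DMF) gives the dienyl acetonide F6, and PPTS in MeOH releases the diol and returns to the route at 11.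

3. Step 14. Hydrogen uptake at the ring alkene next to the quaternary C10 may be slow, and forcing conditions may start to reduce or isomerise the side-chain alkene. The fallback replaces catalytic hydrogenation by a stoichiometric metal-free diimide reduction (2-nitrobenzenesulfonohydrazide, Et3N, CH2Cl2, rt), a concerted syn hydrogen transfer whose rate falls steeply from cis-disubstituted to trisubstituted alkenes. It sets out from 20 and returns at 21; no new compound is made (F0).

**Further compounds**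
F1 | step 13 | (2Z,6R,7R,8E)-6-[(tert-butyldimethylsilyl)oxy]-2,8-dimethyl-7-{(3E)-3-methyl-5-[(4-methoxybenzyl)oxy]pent-3-en-1-yl}undeca-2,8,10-trien-1-ol | C=C/C=C(\C)[C@@H](CC/C(C)=C/COCc1ccc(OC)cc1)[C@H](O[Si](C)(C)C(C)(C)C)CC/C=C(/C)CO
F2 | step 13 | (2Z,6R,7R,8E)-6-[(tert-butyldimethylsilyl)oxy]-2,8-dimethyl-7-{(3E)-3-methyl-5-[(4-methoxybenzyl)oxy]pent-3-en-1-yl}undeca-2,8,10-trienal | C=C/C=C(\C)[C@@H](CC/C(C)=C/COCc1ccc(OC)cc1)[C@H](O[Si](C)(C)C(C)(C)C)CC/C=C(/C)C=O
F3 | step 13 | 8α-[(tert-butyldimethylsilyl)oxy]-15-[(4-methoxybenzyl)oxy]-17-norlabda-1,13E-dien-19-al | CC(C)(C)[Si](C)(C)O[C@@H]1CC[C@@H]2[C@](C)(C=CC[C@]2(C)C=O)[C@H]1CC/C(C)=C/COCc3ccc(OC)cc3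
F4 | step 7 | (4S)-4-{(3R,6E)-6-methyl-8-[(4-methoxybenzyl)oxy]oct-6-en-1-yn-3-yl}-2,2-dimethyl-1,3-dioxolane | C#C[C@@H](CC/C(C)=C/COCc1ccc(OC)cc1)[C@H]2COC(C)(C)O2
F5 | step 7 | (4S)-4-{(1E,3R,6E)-1-iodo-2,6-dimethyl-8-[(4-methoxybenzyl)oxy]octa-1,6-dien-3-yl}-2,2-dimethyl-1,3-dioxolane | I/C=C(\C)[C@@H](CC/C(C)=C/COCc1ccc(OC)cc1)[C@H]2COC(C)(C)O2
F6 | step 7 | (4S)-4-{(3E,5R,8E)-4,8-dimethyl-10-[(4-methoxybenzyl)oxy]deca-1,3,8-trien-5-yl}-2,2-dimethyl-1,3-dioxolane | C=C/C=C(\C)[C@@H](CC/C(C)=C/COCc1ccc(OC)cc1)[C@H]2COC(C)(C)O2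
F0 | step 14 | none | none
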